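**Retrosynthetic overview**
1. (+)-(2R)-Kazinol I is traced back to its 6'-chloro 7-O-TBS derivative (hydrodechlorination, then desilylation). The chlorine is a temporary blocking group on ring B.
2. Key disconnection: the two aryl–prenyl bonds at C3' and C2'. In ring B, C3' is the only hydrogen-bearing carbon ortho to O4' and C2' is para to O5'. Both prenyl groups can therefore come from the catechol oxygens by [3,3] shifts: the O4' 1,1-dimethylallyl group by ortho-Claisen, the O5' prenyl group by Claisen then Cope past the blocked C6' (Cl) and C4' (O).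
3. The bis-ether precursor is a (2R)-flavan. Ring C is the only ring built (O1–C2 bond, Mitsunobu closure with inversion of an (S)-1,3-diarylpropan-1-ol); rings A and B are bought as benzaldehydes, and the key step closes no ring.
4. The carbinol comes from catalytic asymmetric addition of a 2-arylethylzinc (from 2,4-dihydroxybenzaldehyde) to the doubly etherified 2-chloro-3,4-dihydroxybenzaldehyde. The alkyne is semi-hydrogenated only just before the thermal step.

Key step: step 10

Remark: ring B is described in flavan numbering (C1' on C2, O4' and O5' the catechol oxygens, C6' the chlorinated carbon), while substituent names number the same ring as a phenyl group from the carbon bonded to C2. 2-Chloro-3,4-dihydroxybenzaldehyde is taken as purchasable, and its 4-hydroxyl (para to the formyl group) is assumed to be the more acidic one. Prenyl = 3-methylbut-2-enyl, TBS = tert-butyldimethylsilyl, BSA = N,O-bis(trimethylsilyl)acetamide.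

**Route**

Step 1
Reactants: 1 2-chloro-3,4-dihydroxybenzaldehyde; 2 2-methylbut-3-yn-2-ol
Product: 4 2-chloro-3-hydroxy-4-(2-methylbut-3-yn-2-yloxy)benzaldehyde, via 2-methylbut-3-yn-2-yl trifluoroacetate 3 (not isolated)
Conditions: 2, (CF3CO)2O, DBU, MeCN, −5 °C; then 1, DBU (1.1 equiv), CuCl2 (0.5 mol%), MeCN, −5 to 0 °C, argon
Reagents that add atoms: none
Why: Copper-catalysed propargylic substitution through a copper allenylidene should place the tertiary propargyl group on oxygen, and with one equivalent of base the 4-hydroxyl (more acidic, less hindered than the 3-hydroxyl flanked by chlorine) is the phenoxide that reacts.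

Step 2
Reactants: 4 2-chloro-3-hydroxy-4-(2-methylbut-3-yn-2-yloxy)benzaldehyde; 5 1-bromo-3-methylbut-2-ene (prenyl bromide)
Product: 6 2-chloro-3-(prenyloxy)-4-(2-methylbut-3-yn-2-yloxy)benzaldehyde
Conditions: K2CO3, acetone, 40 °C
Reagents that add atoms: none
Why: Williamson ether synthesis, in which the remaining 3-phenoxide attacks the primary allylic carbon of the bromide (SN2) while the aldehyde and the propargyl ether stay inert.

Step 3
Reactants: 7 2,4-dihydroxybenzaldehyde
Product: 8 2,4-bis(TBS-oxy)benzaldehyde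
Conditions: TBSCl (2.4 equiv), imidazole, DMF, rt
Reagents that add atoms: tert-butyldimethylsilyl chloride, CC(C)(C)[Si](C)(C)Cl
Why: Silylation of both phenols removes the acidic hydrogens that the later organozinc reagent would not tolerate.

Step 4
Reactants: 8 2,4-bis(TBS-oxy)benzaldehyde
Product: 9 2,4-bis(TBS-oxy)styrene
Conditions: Ph3PCH3Br, n-BuLi, THF, 0 °C to rt
Reagents that add atoms: methyltriphenylphosphonium bromide, C[P+](c1ccccc1)(c1ccccc1)c1ccccc1.[Br-]
Why: Wittig methylenation of the aldehyde with a non-stabilised ylide, which does not attack aryl silyl ethers at this temperature.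

Step 5
Reactants: 9 2,4-bis(TBS-oxy)styrene; 6 2-chloro-3-(prenyloxy)-4-(2-methylbut-3-yn-2-yloxy)benzaldehyde
Product: 12 (1S)-3-[2,4-bis(TBS-oxy)phenyl]-1-[2-chloro-3-(prenyloxy)-4-(2-methylbut-3-yn-2-yloxy)phenyl]propan-1-ol, via 2-arylethyl(diethyl)borane 10 (not isolated), via bis(2-arylethyl)zinc 11 (not isolated)
Conditions: 9 (4 equiv), Et2BH (from BH3·SMe2 + Et3B), Et2O, 0 °C to rt; Et2Zn (neat), 0 °C, then volatiles removed in vacuo; Ti(OiPr)4, (1R,2R)-1,2-bis(trifluoromethanesulfonamido)cyclohexane (8 mol%), 6, toluene, −20 °C; aq NH4Cl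
Reagents that add atoms: none
Why: Anti-Markovnikov hydroboration and boron-to-zinc exchange give a salt-free primary dialkylzinc, which adds to the aryl aldehyde under Ti(OiPr)4/bis(sulfonamide) catalysis (catalytic asymmetric dialkylzinc addition); the (1R,2R) ligand sends the alkyl group to the Si face, the sense in which benzaldehyde and Et2Zn give (S)-1-phenylpropan-1-ol, so C1 should be S, and at −20 °C in toluene the terminal alkyne is not expected to be zincated.

Step 6
Reactants: 12 the (1S)-bis(TBS) carbinol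
Product: 13 (1S)-1-[2-chloro-3-(prenyloxy)-4-(2-methylbut-3-yn-2-yloxy)phenyl]-3-(2,4-dihydroxyphenyl)propan-1-ol
Conditions: TBAF (2.2 equiv), AcOH, THF, 0 °C
Reagents that add atoms: none
Why: Fluoride-mediated desilylation cleaves both aryl silyl ethers and leaves the secondary alcohol, the two ethers and the alkyne untouched, with acetic acid buffering the phenoxides.

Step 7
Reactants: 13 the (1S)-triol
Product: 14 (2R)-2-[2-chloro-3-(prenyloxy)-4-(2-methylbut-3-yn-2-yloxy)phenyl]chroman-7-ol
Conditions: PPh3, diisopropyl azodicarboxylate, THF (0.01 M), 0 °C to rt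
Reagents that add atoms: none
Why: Intramolecular Mitsunobu etherification, in which the ortho phenol displaces the benzylic oxyphosphonium by SN2 in a 6-exo-tet closure, so the S carbinol carbon becomes C2 with R configuration; high dilution keeps the second phenol from reacting between molecules.

Step 8
Reactants: 14 the (2R)-chroman-7-ol
Product: 15 (2R)-7-(TBS-oxy)-2-[2-chloro-3-(prenyloxy)-4-(2-methylbut-3-yn-2-yloxy)phenyl]chroman
Conditions: TBSCl, imidazole, CH2Cl2, rt
Reagents that add atoms: tert-butyldimethylsilyl chloride, CC(C)(C)[Si](C)(C)Cl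
Why: Silylation of the only free hydroxyl gives a ring A cap that should survive the thermal step and chromatography.

Step 9
Reactants: 15 the (2R)-7-TBS propargyl ether
Product: 16 (2R)-7-(TBS-oxy)-2-[2-chloro-3-(prenyloxy)-4-(2-methylbut-3-en-2-yloxy)phenyl]chroman
Conditions: H2 (1 atm), Pd/CaCO3 poisoned with Pb(OAc)2, quinoline, EtOAc, rt; used without delay
Reagents that add atoms: none
Why: Semi-hydrogenation of the terminal alkyne on lead-poisoned palladium should stop at the alkene without reducing the trisubstituted prenyl double bond or the aryl chloride, and the heat-sensitive tertiary allyl ether is made only now.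

Step 10
Reactants: 16 the (2R)-7-TBS bis-ether
Product: 19 (2R)-6'-chlorokazinol I 7-TBS ether, via 4'-O-trimethylsilyl 3'-prenyl ether 17 (not isolated), via 4',5'-bis(trimethylsilyl) ether 18 (not isolated)
Conditions: BSA (6 equiv), 1,2-dichlorobenzene, sealed tube, argon, 120 °C then 185 °C; then MeOH, citric acid (cat.), rt
Reagents that add atoms: none
Why: Proposed new method: two sigmatropic relays are run on one catechol bis-ether in one flask, which is untested as a tandem; the closest known reaction types are the ortho-Claisen rearrangement of aryl 1,1-dimethylallyl ethers and the para-Claisen (Claisen then Cope) rearrangement of prenyl ethers of phenols with both ortho positions blocked. At about 120 °C the tertiary allyl ether on O4' should pass through a chair [3,3] transition state to C3', the only ortho carbon bearing hydrogen, with allylic inversion to a normal prenyl group, and BSA should cap the new phenol at once as 17. At about 185 °C the prenyl group on O5' can reach only C6' (chlorine) or C4' (silyloxy), where the dienone cannot enolise, so a Cope [3,3] shift should carry it on to C2', para to O5', with a second inversion that restores the prenyl orientation, and enolisation then silylation gives 18. No ring is closed and no stereocentre is formed; C2 should keep its R configuration because the silylated O4' cannot open ring C through a para-quinone methide and no acid is present. The selectivity needed is regiochemical (C3' and C2' only) and rests on the chlorine at C6' and the oxygen at C4', while attack of the first group on C5' gives a dienone that can only revert; the crowded C6' dienone is expected to undergo the Cope shift faster than it loses chlorine. Mild methanolysis then frees the two catechol hydroxyls and leaves the TBS ether in place.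

Step 11
Reactants: 19 (2R)-6'-chlorokazinol I 7-TBS ether
Product: 20 (2R)-kazinol I 7-TBS ether
Conditions: Pd(OAc)2 (5 mol%), 2-dicyclohexylphosphino-2',4',6'-triisopropylbiphenyl (XPhos, 10 mol%), HCO2Na, DMF/H2O, 90 °C, argon
Reagents that add atoms: none
Why: Palladium-catalysed transfer hydrodechlorination (oxidative addition of the hindered C6'–Cl bond to zerovalent palladium on the bulky electron-rich phosphine, chloride–formate exchange, loss of CO2, C–H reductive elimination), which should spare the prenyl double bonds because neither H2 nor a heterogeneous metal is present.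

Step 12
Reactants: 20 (2R)-kazinol I 7-TBS ether
Product: 21 (+)-(2R)-kazinol I
Conditions: TBAF, AcOH, THF, 0 °C, argon
Reagents that add atoms: none
Why: Fluoride-mediated cleavage of the aryl silyl ether under acetic acid buffer, which keeps the air-sensitive diprenyl catechol protonated.

**Compound list**
1 | 2-chloro-3,4-dihydroxybenzaldehyde | O=Cc1ccc(O)c(O)c1Cl | starting material
2 | 2-methylbut-3-yn-2-ol | CC(C)(O)C#C | starting material
3 | 2-methylbut-3-yn-2-yl trifluoroacetate | CC(C)(C#C)OC(=O)C(F)(F)F | intermediate (not isolated)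
4 | 2-chloro-3-hydroxy-4-(2-methylbut-3-yn-2-yloxy)benzaldehyde | O=Cc1ccc(OC(C)(C)C#C)c(O)c1Cl | intermediate
5 | 1-bromo-3-methylbut-2-ene (prenyl bromide) | CC(C)=CCBr | starting material
6 | 2-chloro-3-(3-methylbut-2-enyloxy)-4-(2-methylbut-3-yn-2-yloxy)benzaldehyde | O=Cc1ccc(OC(C)(C)C#C)c(OCC=C(C)C)c1Cl | intermediate
7 | 2,4-dihydroxybenzaldehyde | O=Cc1ccc(O)cc1O | starting material
8 | 2,4-bis(tert-butyldimethylsilyloxy)benzaldehyde | O=Cc1ccc(O[Si](C)(C)C(C)(C)C)cc1O[Si](C)(C)C(C)(C)C | intermediate
9 | 2,4-bis(tert-butyldimethylsilyloxy)styrene | C=Cc1ccc(O[Si](C)(C)C(C)(C)C)cc1O[Si](C)(C)C(C)(C)C | intermediate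
10 | {2-[2,4-bis(tert-butyldimethylsilyloxy)phenyl]ethyl}diethylborane | CCB(CC)CCc1ccc(O[Si](C)(C)C(C)(C)C)cc1O[Si](C)(C)C(C)(C)C | intermediate (not isolated)
11 | bis{2-[2,4-bis(tert-butyldimethylsilyloxy)phenyl]ethyl}zinc | CC(C)(C)[Si](C)(C)Oc1ccc(CC[Zn]CCc2ccc(O[Si](C)(C)C(C)(C)C)cc2O[Si](C)(C)C(C)(C)C)c(O[Si](C)(C)C(C)(C)C)c1 | intermediate (not isolated)
12 | (1S)-3-[2,4-bis(tert-butyldimethylsilyloxy)phenyl]-1-[2-chloro-3-(3-methylbut-2-enyloxy)-4-(2-methylbut-3-yn-2-yloxy)phenyl]propan-1-ol | O[C@@H](CCc1ccc(O[Si](C)(C)C(C)(C)C)cc1O[Si](C)(C)C(C)(C)C)c1ccc(OC(C)(C)C#C)c(OCC=C(C)C)c1Cl | intermediate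
13 | (1S)-1-[2-chloro-3-(3-methylbut-2-enyloxy)-4-(2-methylbut-3-yn-2-yloxy)phenyl]-3-(2,4-dihydroxyphenyl)propan-1-ol | O[C@@H](CCc1ccc(O)cc1O)c1ccc(OC(C)(C)C#C)c(OCC=C(C)C)c1Cl | intermediate
14 | (2R)-2-[2-chloro-3-(3-methylbut-2-enyloxy)-4-(2-methylbut-3-yn-2-yloxy)phenyl]chroman-7-ol | C#CC(C)(C)Oc1ccc([C@H]2CCc3ccc(O)cc3O2)c(Cl)c1OCC=C(C)C | intermediate
15 | (2R)-7-(tert-butyldimethylsilyloxy)-2-[2-chloro-3-(3-methylbut-2-enyloxy)-4-(2-methylbut-3-yn-2-yloxy)phenyl]chroman | C#CC(C)(C)Oc1ccc([C@H]2CCc3ccc(O[Si](C)(C)C(C)(C)C)cc3O2)c(Cl)c1OCC=C(C)C | intermediate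
16 | (2R)-7-(tert-butyldimethylsilyloxy)-2-[2-chloro-3-(3-methylbut-2-enyloxy)-4-(2-methylbut-3-en-2-yloxy)phenyl]chroman | C=CC(C)(C)Oc1ccc([C@H]2CCc3ccc(O[Si](C)(C)C(C)(C)C)cc3O2)c(Cl)c1OCC=C(C)C | intermediate (key-step precursor)
17 | (2R)-7-(tert-butyldimethylsilyloxy)-2-[2-chloro-3-(3-methylbut-2-enyloxy)-5-(3-methylbut-2-enyl)-4-(trimethylsilyloxy)phenyl]chroman | CC(C)=CCOc1c(Cl)c([C@H]2CCc3ccc(O[Si](C)(C)C(C)(C)C)cc3O2)cc(CC=C(C)C)c1O[Si](C)(C)C | intermediate (not isolated)
18 | (2R)-7-(tert-butyldimethylsilyloxy)-2-[2-chloro-5,6-bis(3-methylbut-2-enyl)-3,4-bis(trimethylsilyloxy)phenyl]chroman | CC(C)=CCc1c([C@H]2CCc3ccc(O[Si](C)(C)C(C)(C)C)cc3O2)c(Cl)c(O[Si](C)(C)C)c(O[Si](C)(C)C)c1CC=C(C)C | intermediate (not isolated)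
19 | (2R)-6'-chlorokazinol I 7-TBS ether: 3-chloro-4-[(2R)-7-(tert-butyldimethylsilyloxy)chroman-2-yl]-5,6-bis(3-methylbut-2-enyl)benzene-1,2-diol | CC(C)=CCc1c([C@H]2CCc3ccc(O[Si](C)(C)C(C)(C)C)cc3O2)c(Cl)c(O)c(O)c1CC=C(C)C | intermediate (key-step product)
20 | (2R)-kazinol I 7-TBS ether: 5-[(2R)-7-(tert-butyldimethylsilyloxy)chroman-2-yl]-3,4-bis(3-methylbut-2-enyl)benzene-1,2-diol | CC(C)=CCc1c([C@H]2CCc3ccc(O[Si](C)(C)C(C)(C)C)cc3O2)cc(O)c(O)c1CC=C(C)C | intermediate
21 | (+)-(2R)-kazinol I | CC(C)=CCc1c([C@H]2CCc3ccc(O)cc3O2)cc(O)c(O)c1CC=C(C)C | target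

**Step count**
Total: 12 steps. Longest linear sequence: 10 steps (steps 1, 2, 5–12, or equally 3–12).

**Steps most likely to fail**

1. Step 10 (the labelled step). What may go wrong: at the hot stage the O5' prenyl ether may fragment with loss of isoprene, the C6' dienone may lose chlorine before the Cope shift, or the hindered O4' phenol may escape silylation and open ring C. Fallback, from 16 to 21, known chemistry only: the one-flask cascade is given up and its two halves are run as separate, individually precedented rearrangements with a robust cap between them.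
   - Heating 16 with BSA in toluene at 110–120 °C triggers only the ortho-Claisen shift and gives 17, which is methanolysed and isolated as the phenol (2R)-7-(TBS-oxy)-2-[2-chloro-4-hydroxy-3-(prenyloxy)-5-prenylphenyl]chroman F1.
   - TBSCl and imidazole convert it into the purifiable 4'-O-TBS ether F2.
   - F2 is then submitted alone to the para-Claisen (Claisen then Cope) rearrangement in 1,2-dichlorobenzene at 185–190 °C. The liberated 5'-hydroxyl has no ortho prenyl group and is meta to C1', so it needs no trap, and the product is the 5'-phenol 4'-O-TBS ether of 6'-chlorokazinol I 7-TBS ether F3.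
   - Hydrodechlorination as in step 11 gives the bis(TBS) ether of kazinol I F4, and TBAF/AcOH removes both silyl groups to reach 21.

2. Step 11. What may go wrong: oxidative addition into the hindered, electron-rich C–Cl bond next to a free phenol may be slow, the catechol may bind or be oxidised by palladium, and a palladium hydride may move the prenyl double bonds. Fallback, from 19 to 20: the reduction is moved to an electron-poorer, phenol-free substrate.
   - Ac2O and pyridine convert 19 into the 4',5'-diacetate of 6'-chlorokazinol I 7-TBS ether F5.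
   - The formate reduction (Pd(OAc)2, the same phosphine, HCO2Na) is run on F5, where the ring is less electron-rich and no phenoxide can bind the metal, to give the 4',5'-diacetate of kazinol I 7-TBS ether F6.
   - NH3 in MeOH at 0 °C under argon cleaves the two aryl acetates and returns 20.

3. Step 5. What may go wrong: the dialkylzinc may zincate the terminal alkyne, alkyl transfer to the ortho-chloro aldehyde may be sluggish, or the facial selectivity may be poor. Fallback, from 9 and 6 to 12: C–C bond formation is separated from the setting of the stereocentre.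
   - 9 is hydroborated with 9-BBN and oxidised with NaBO3·4H2O to 2-[2,4-bis(TBS-oxy)phenyl]ethanol F7.
   - CBr4 and PPh3 give 1-(2-bromoethyl)-2,4-bis(TBS-oxy)benzene F8.
   - Mg in THF gives 2-[2,4-bis(TBS-oxy)phenyl]ethylmagnesium bromide F9, which adds to 6 at −78 °C (Grignard addition) to give the racemic form of the carbinol, rac-12 F10.
   - Dess–Martin periodinane with NaHCO3 oxidises it to the ketone 3-[2,4-bis(TBS-oxy)phenyl]-1-[2-chloro-3-(prenyloxy)-4-(2-methylbut-3-yn-2-yloxy)phenyl]propan-1-one F11.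
   - CBS reduction with (R)-2-methyl-CBS-oxazaborolidine and catecholborane in toluene at −78 °C, conditions that leave the alkyne and the prenyl group alone, should give (S)-12.

Further compounds
F1 | step 10 | (2R)-7-(tert-butyldimethylsilyloxy)-2-[2-chloro-4-hydroxy-3-(3-methylbut-2-enyloxy)-5-(3-methylbut-2-enyl)phenyl]chroman | CC(C)=CCOc1c(Cl)c([C@H]2CCc3ccc(O[Si](C)(C)C(C)(C)C)cc3O2)cc(CC=C(C)C)c1O
F2 | step 10 | (2R)-7-(tert-butyldimethylsilyloxy)-2-[4-(tert-butyldimethylsilyloxy)-2-chloro-3-(3-methylbut-2-enyloxy)-5-(3-methylbut-2-enyl)phenyl]chroman | CC(C)=CCOc1c(Cl)c([C@H]2CCc3ccc(O[Si](C)(C)C(C)(C)C)cc3O2)cc(CC=C(C)C)c1O[Si](C)(C)C(C)(C)C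
F3 | step 10 | 6-(tert-butyldimethylsilyloxy)-2-chloro-3-[(2R)-7-(tert-butyldimethylsilyloxy)chroman-2-yl]-4,5-bis(3-methylbut-2-enyl)phenol | CC(C)=CCc1c([C@H]2CCc3ccc(O[Si](C)(C)C(C)(C)C)cc3O2)c(Cl)c(O)c(O[Si](C)(C)C(C)(C)C)c1CC=C(C)C
F4 | step 10 | 2-(tert-butyldimethylsilyloxy)-5-[(2R)-7-(tert-butyldimethylsilyloxy)chroman-2-yl]-3,4-bis(3-methylbut-2-enyl)phenol | CC(C)=CCc1c([C@H]2CCc3ccc(O[Si](C)(C)C(C)(C)C)cc3O2)cc(O)c(O[Si](C)(C)C(C)(C)C)c1CC=C(C)C
F5 | step 11 | (2R)-6'-chlorokazinol I 7-TBS ether 4',5'-diacetate | CC(C)=CCc1c([C@H]2CCc3ccc(O[Si](C)(C)C(C)(C)C)cc3O2)c(Cl)c(OC(C)=O)c(OC(C)=O)c1CC=C(C)C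
F6 | step 11 | (2R)-kazinol I 7-TBS ether 4',5'-diacetate | CC(C)=CCc1c([C@H]2CCc3ccc(O[Si](C)(C)C(C)(C)C)cc3O2)cc(OC(C)=O)c(OC(C)=O)c1CC=C(C)C
F7 | step 5 | 2-[2,4-bis(tert-butyldimethylsilyloxy)phenyl]ethanol | OCCc1ccc(O[Si](C)(C)C(C)(C)C)cc1O[Si](C)(C)C(C)(C)C
F8 | step 5 | 1-(2-bromoethyl)-2,4-bis(tert-butyldimethylsilyloxy)benzene | BrCCc1ccc(O[Si](C)(C)C(C)(C)C)cc1O[Si](C)(C)C(C)(C)C
F9 | step 5 | 2-[2,4-bis(tert-butyldimethylsilyloxy)phenyl]ethylmagnesium bromide | Br[Mg]CCc1ccc(O[Si](C)(C)C(C)(C)C)cc1O[Si](C)(C)C(C)(C)C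
F10 | step 5 | racemic 3-[2,4-bis(tert-butyldimethylsilyloxy)phenyl]-1-[2-chloro-3-(3-methylbut-2-enyloxy)-4-(2-methylbut-3-yn-2-yloxy)phenyl]propan-1-ol | OC(CCc1ccc(O[Si](C)(C)C(C)(C)C)cc1O[Si](C)(C)C(C)(C)C)c1ccc(OC(C)(C)C#C)c(OCC=C(C)C)c1Cl
F11 | step 5 | 3-[2,4-bis(tert-butyldimethylsilyloxy)phenyl]-1-[2-chloro-3-(3-methylbut-2-enyloxy)-4-(2-methylbut-3-yn-2-yloxy)phenyl]propan-1-one | O=C(CCc1ccc(O[Si](C)(C)C(C)(C)C)cc1O[Si](C)(C)C(C)(C)C)c1ccc(OC(C)(C)C#C)c(OCC=C(C)C)c1Cl
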